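Decide now whether the flask is stopped at 20 h, as north, or left to 40 h, as south-east. The charges are the same, so the decision hangs on what the later stretch of time adds.

common to all: second end groups 1.96 M
- ochre: first end groups 2.8 M; run made earlier
- south-east: first end groups 2.0 M; time 40 h
- north: first end groups 2.0 M; time 20 h

ochre run (percent of the first end groups charged)

| time / h | links / % | first end groups / % |
|---|---|---|
| 3.00 | 14.4 | 85.2 |
| 8.00 | 28.7 | 71.6 |
| 15.0 | 38.9 | 60.5 |
| 25.0 | 45.6 | 54.7 |

(standard deviation of a reading: 0.3 percentage points)



1. which one finishes higher in amount of links, in percent of the first end groups charged ("neither" within 2 percentage points) (south-east / north / neither)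
2. amount of links at the end, in percent of the first end groups charged, south-east
3. amount of links at the end, in percent of the first end groups charged, north

The ochre run shows how quickly the climb in links dies away. Links formed at 0.0408 M h⁻¹ between the readings at 8.00 h and 15.0 h, then at 0.0188 M h⁻¹ up to 25.0 h, and the midpoints of these intervals lie 8.50 h apart. Dividing that spacing by the base-ten logarithm of the rate ratio gives the time in which the rate falls by one power of ten. This decade time, a relaxation time counted in powers of ten, reads 25.2 h, subject to the scatter and taken from a richer charge of first end groups.

If the gap to rest shrinks at that pace, the extra 20.0 h cuts it by a factor of 6.22. Starting from the forecast's rest at 60.0% and its north value, the gap of 12 percentage points closes by 10 points, which is more than the margin. This reckoning therefore leaves the flask to 40 h and expects 58.0% of links, above the forecast's figure.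

The forecast names south-east, with 56.5% for south-east and 47.7% for north: “South-east therefore finishes higher, mainly because it runs longer”.

    first end groups + second end groups ⇌ links + released group (K = 4.20, k = 0.0300 L mol⁻¹ h⁻¹)
    second end groups + links → over-reaction product (k = 7.70 × 10⁻⁴ L mol⁻¹ h⁻¹)
    2 second end groups → homo dimer (k = 0.00270 L mol⁻¹ h⁻¹)

South-east finishes higher, with 57.3% of links against 48.3% for north, but it has not come to rest. In north at 20.0 h, the relaxation half-life of the step forming links, by that step alone and both ways together, is 10.1 h, which makes a decade time of 33.5 h, longer than the 25.2 h read from the ochre run. At that pace, ten times the time adds about 10.7 decade times to south-east and 5.37 to north. North then holds 54.5% of links at 200 h. In south-east, over-reaction product goes from 1.06% to 6.38% and homo dimer from 0.108 M to 0.232 M, while links fall to 48.5% at 400 h.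

The data stem from a simulated flask on assumed constants.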